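## Analysis of the target

Compound 15 is a flavone, a 4H-chromen-4-one. Its benzo ring (ring A) carries methoxy groups at C5 and C8 and a free hydroxyl at C7, the pyranone (ring C) is unsubstituted at C3, and C2 bears ring B, a 3',5'-dihydroxy-4'-methoxyphenyl group. The molecule is flat and has no stereocentre, so the task is purely regiochemical: eight oxygen atoms on eighteen carbons must be placed and told apart. Ring A is a 1,2,3,5-tetraoxygenated benzene (O1, O8, O7 and O5 around C8a to C5) with a single C–H at C6, and its C7 hydroxyl must stay free while the oxygens at C5 and C8 are methyl ethers. Ring B has the reverse of the pattern that gallates give easily: the central oxygen is methylated and the two outer ones are free. The sensitive points are the three phenols on electron-rich rings (oxidised easily under basic, aerobic conditions), the pyranone (opened at C2 by hydroxide or amines) and the C5 methyl ether peri to the carbonyl (the first to be lost to Lewis acids). The difficulty lies less in ring formation than in joining two densely oxygenated, differently protected arenes without a long protecting-group sequence. The feature the route rests on is C2: a single sp2 carbon bonded only to C1' of ring B, to C3 and to O1, which is a ketone carbonyl in the open-chain 1,3-diketone form of ring C. It can therefore be supplied as carbon monoxide between a ring B aryl iodide and the methyl carbon (the future C3) of a ring A acetophenone.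

## Retrosynthetic reasoning

The O1–C2 bond of ring C in 15 is cut first. This gives a 2-hydroxyaryl 1,3-diketone, and because the ring closes under acid, the three free phenols can be carried as methoxymethyl ethers that are cleaved in the same operation. The precursor is diketone 13, and the deprotected diketone 14 is passed through without isolation. Only the hydroxyl ortho to the chain on ring A can reach the ring B carbonyl, so the closure has one outcome. The forward step must cleave three acetals and dehydrate without touching the three methyl ethers.

In 13 both bonds at the ring B carbonyl carbon (the future C2), C1'–C2 and C2–C3, are cut together. Cutting only C2–C3 would be a Claisen disconnection and would require ring B as a carboxylic acid derivative. Cutting both lets that carbon come from carbon monoxide 12 and ring B from aryl iodide 5, while acetophenone 11 supplies C3 as its enolate. The route becomes convergent, and both aromatic fragments can descend from one intermediate. The forward reaction must insert 12 into the aryl–palladium bond before the enolate is arylated directly, and it must tolerate the free, chelated phenol of 11, which later becomes O1.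

Ketone 11 is traced to dihydroxyacetophenone 10 by removing the methoxymethyl group from the oxygen para to the acetyl group (the future O7). The two hydroxyls of 10 differ sharply: one is hydrogen-bonded to the carbonyl and crowded by two ortho substituents, the other is exposed and more acidic. The forward protection therefore needs no further differentiation.

The aryl–acetyl bond of 10 is cut to give 2,5-dimethoxybenzene-1,3-diol 8. This resorcinol has a mirror plane through its two methoxy-bearing carbons, so its two ring hydrogens are equivalent, and each lies ortho to one hydroxyl and para to the other. A Friedel–Crafts acetylation can give only one ketone, and it places the carbonyl next to the oxygen that becomes O1.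

Diol 8 is taken back through its bis(methoxymethyl) ether 7 to phenol 6 by cutting the O–CH3 bond at C5. The detour through protected compounds is needed because the C5 oxygen must be methylated while the two flanking oxygens, which must end up free, are masked.

Phenol 6 and iodide 5 share one carbon skeleton and differ only in the atom at C5. The C–O bond of 6 and the C–I bond of 5 are both traced to the C–B bond of arylboronate 4, which thus feeds ring A by oxidation and ring B by ipso-iodination.

The C–B bond of 4 is cut to give arene 2 and bis(pinacolato)diboron 3. C5 of 2 is meta to both acetal oxygens, a position electrophilic substitution does not reach. It is, however, the only ring position without an ortho neighbour, which is what a sterically governed C–H borylation selects.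

Arene 2 is the bis(methoxymethyl) ether of commercial 2-methoxyresorcinol 1. Compound 1 already holds a methylated oxygen between two free ones, the pattern ring B needs at O3', O4' and O5' and ring A needs at O1, O8 and O7.

## Alternatives that were turned down

Alternative 1: ring A is built by a Moore benzannulation. The disconnection runs through ring A itself, cutting C4a–C5 and tracing C5 to C8 back to a four-membered ring.
- Forward key step: heating hydroxycyclobutenone A2 opens the cyclobutenone to a dienylketene. Its ketene carbon closes onto the dihydropyran carbon (6π closure, forming C4a–C5), and tautomerisation gives hydroquinone A1.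
- For: O5 and O8 appear as free hydroquinone hydroxyls while O7 arrives as a benzyl ether, so the 5,8-dimethoxy/7-hydroxy differentiation is built in. On this point it is stronger than the chosen route, which relies on a selective protection (step 8).
- Against: A1 is a chroman-4-ol silyl ether with C2 as a methylene group. It contains no ring B and no C2–C1' bond. After A1 the route still needs methylation, desilylation, oxidation to the chromanone, dehydrogenation to the chromone, arylation at C2 and debenzylation. A2 itself must be assembled from an organolithium and a four-membered diketone. A1 is an air-sensitive hydroquinone, and its C4 stereocentre is made only to be destroyed.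
- Comparison: the chosen route buys ring A as an aromatic compound and spends its steps only on the substituent pattern. It has one step after the key step, against at least six here. In place of built-in differentiation it offers the symmetry of 8 and the hydrogen bond in 10.

Alternative 2: ring C is closed at O1–C8a by anodic C–H etherification. The precursor is diketone A4, whose ring A carries hydrogen at the carbon that becomes C8a.
- Forward key step: anodic oxidation of ring A of A4 to its radical cation, attack of the enol oxygen at C8a, and loss of two electrons and two protons give flavone A3. Hydrogenolysis of three benzyl ethers would finish the synthesis.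
- For: ring A needs only three oxygens, so the borylation, oxidation and methylation sequence leading to 8 is not needed. On paper this is the shortest route, and in step economy for ring A it is stronger than the chosen one.
- Against: ring A of A4 is a para-dimethoxyarene. Radical cations of such rings are normally captured at the methoxy-bearing ipso carbons, and the enol oxygen reaches the methoxy-bearing ortho carbon (the future C5) as easily as C8a. Ring B and the three benzyl ethers are oxidised at similar potentials, and A3 is more easily oxidised than A4. The enol of a 1,3-diketone is a weak nucleophile. Closing a chromone by anodic attack of a diketone enol on an arene is not an established reaction for this substrate class, so the one untested step would be the ring-forming step.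
- Comparison: the chosen route spends more steps to place O1 on ring A early by routine chemistry, and in return its key step is a known reaction with a chemoselectivity question only.

Alternative 3: ring B is built from a vinamidinium salt and a dialkoxy ketone, cutting C2'–C3' and C5'–C6'.
- Forward key step: ketone A7 condenses through both α-carbons with the two electrophilic termini of chromonyl vinamidinium salt A6 under a strong alkoxide base. Loss of both amine groups aromatises the new ring to phenol A5, whose C4' is the former carbonyl carbon.
- For: the 4'-hydroxyl appears free between two benzyl ethers, so the 3',5'-dihydroxy-4'-methoxy pattern follows from one methylation without ambiguity. The advantage is real, but the chosen route obtains the same pattern by purchase, since 1 already has it.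
- Against: A6 contains the complete ring A and ring C system. All the ring A work of the chosen route, up to an analogue of 11, would have to be done first, followed by chromone formation and vinamidinium formation. The chromone C2 is electrophilic, and both the alkoxide and the liberated secondary amine can open the pyranone, so the key step runs under the conditions the substrate tolerates least. Methylation and hydrogenolysis still follow A5.
- Comparison: the route is longer than the chosen one and builds a benzene ring that commerce provides.

Key step: step 9

## Route

Step 1
Reactants: 1 2-methoxybenzene-1,3-diol (2-methoxyresorcinol)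
Product: 2 2-methoxy-1,3-bis(methoxymethoxy)benzene
Conditions: MOMCl (2.5 equiv), i-Pr2NEt, CH2Cl2, 0 °C to rt
Reagents that add atoms: chloromethyl methyl ether (MOMCl), COCCl
Why: O-alkylation of both phenols with an α-chloro ether gives the bis-acetal. The methoxymethyl ethers withstand the basic, oxidative and palladium steps that follow and are removed at the end by acid.

Step 2
Reactants: 2 2-methoxy-1,3-bis(methoxymethoxy)benzene; 3 bis(pinacolato)diboron
Product: 4 2-[4-methoxy-3,5-bis(methoxymethoxy)phenyl]-4,4,5,5-tetramethyl-1,3,2-dioxaborolane
Conditions: [Ir(OMe)(cod)]2 (1.5 mol%), 4,4'-di-tert-butyl-2,2'-bipyridine (3 mol%), THF, 80 °C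
Reagents that add atoms: none
Why: Iridium-catalysed aromatic C–H borylation is governed by sterics. In the 1,2,3-trisubstituted ring of 2 only C5 has no ortho substituent, so boron should enter there, whereas electrophilic substitution would go to C4.

Step 3
Reactants: 4 2-[4-methoxy-3,5-bis(methoxymethoxy)phenyl]-4,4,5,5-tetramethyl-1,3,2-dioxaborolane
Product: 5 5-iodo-2-methoxy-1,3-bis(methoxymethoxy)benzene
Conditions: CuI (10 mol%), 1,10-phenanthroline (20 mol%), KI (1.5 equiv), MeOH/H2O, air, 80 °C
Reagents that add atoms: potassium iodide, [K+].[I-]
Why: Copper-mediated ipso-iododeboronation transfers the aryl group from boron to copper and forms the C–I bond after aerobic oxidation, so iodine lands where boron was. The medium is neutral and leaves the acetals intact.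

Step 4
Reactants: 4 2-[4-methoxy-3,5-bis(methoxymethoxy)phenyl]-4,4,5,5-tetramethyl-1,3,2-dioxaborolane
Product: 6 4-methoxy-3,5-bis(methoxymethoxy)phenol
Conditions: 30% H2O2 (aq), NaOH (aq), THF, 0 °C to rt
Reagents that add atoms: hydrogen peroxide, OO
Why: Hydroperoxide adds to boron and the aryl group migrates from boron to oxygen; hydrolysis of the borate gives the phenol. The basic medium spares the acetals, and the low temperature limits over-oxidation of the electron-rich phenol.

Step 5
Reactants: 6 4-methoxy-3,5-bis(methoxymethoxy)phenol
Product: 7 2,5-dimethoxy-1,3-bis(methoxymethoxy)benzene
Conditions: MeI, K2CO3, acetone, reflux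
Reagents that add atoms: iodomethane, CI
Why: Williamson ether synthesis on the only free hydroxyl; this fixes the future C5 methoxy group while the two flanking oxygens are masked.

Step 6
Reactants: 7 2,5-dimethoxy-1,3-bis(methoxymethoxy)benzene
Product: 8 2,5-dimethoxybenzene-1,3-diol
Conditions: HCl (cat.), MeOH, 50 °C, under Ar
Reagents that add atoms: none
Why: Acid-catalysed acetal exchange removes both methoxymethyl groups, the solvent trapping each as dimethoxymethane. The aryl methyl ethers are stable to dilute acid, and the product is the symmetric resorcinol.

Step 7
Reactants: 8 2,5-dimethoxybenzene-1,3-diol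
Product: 10 1-(2,4-dihydroxy-3,6-dimethoxyphenyl)ethan-1-one, via difluoroboron chelate 9 (not isolated)
Conditions: AcOH, BF3·OEt2, 80 °C; then H2O/EtOH, reflux
Reagents that add atoms: acetic acid, CC(=O)O
Why: Friedel–Crafts acetylation of a strongly activated resorcinol. The two ring positions are equivalent by symmetry, so one ketone results. It is held as its difluoroboron chelate, which deactivates the ring towards a second acylation and is hydrolysed on aqueous heating.

Step 8
Reactants: 10 1-(2,4-dihydroxy-3,6-dimethoxyphenyl)ethan-1-one
Product: 11 1-[2-hydroxy-3,6-dimethoxy-4-(methoxymethoxy)phenyl]ethan-1-one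
Conditions: MOMCl (1.1 equiv), i-Pr2NEt, CH2Cl2, 0 °C
Reagents that add atoms: chloromethyl methyl ether (MOMCl), COCCl
Why: Selective O-alkylation. The 2-hydroxyl is hydrogen-bonded to the carbonyl and flanked by two ortho substituents, while the 4-hydroxyl, para to the acetyl group, is more acidic and unhindered, so one equivalent of reagent should protect only the latter.

Step 9
Reactants: 11 1-[2-hydroxy-3,6-dimethoxy-4-(methoxymethoxy)phenyl]ethan-1-one; 5 5-iodo-2-methoxy-1,3-bis(methoxymethoxy)benzene; 12 carbon monoxide
Product: 13 1-[2-hydroxy-3,6-dimethoxy-4-(methoxymethoxy)phenyl]-3-[4-methoxy-3,5-bis(methoxymethoxy)phenyl]propane-1,3-dione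
Conditions: 11, NaN(SiMe3)2 (2.1 equiv), THF, 0 °C; then 5 (1.1 equiv), Pd(dba)2 (5 mol%), Xantphos (5 mol%), CO (1 atm), 1,4-dioxane, 80 °C, with further NaN(SiMe3)2 (1.1 equiv) added slowly; AcOH quench
Reagents that add atoms: none
Why: Zerovalent palladium ligated by Xantphos inserts into the C–I bond of 5, which has no ortho substituent, and the electron-rich arylpalladium iodide takes up CO by migratory insertion to give a divalent aroylpalladium complex. The sodium enolate of 11, present as the phenoxide–enolate dianion, displaces iodide, and C–C reductive elimination joins the acyl carbon to the methyl carbon, so C1'–C2 and C2–C3 form in one catalytic cycle and the carbon of 12 becomes C2. If the phenoxide oxygen takes the acyl group first, the resulting aryl ester should be carried on to the same diketone by Baker–Venkataraman O-to-C acyl transfer under the excess base, so both channels converge on 13. The closest known reaction type is the palladium-catalysed carbonylative α-arylation of ketones with aryl iodides to 1,3-diketones, which has been applied to 2-hydroxyacetophenones as a way into flavones. No ring is closed and no stereocentre is formed in this step. The selectivity needed is acyl transfer over direct α-arylation: the CO atmosphere and the wide bite angle of Xantphos should make CO insertion faster than enolate capture by the arylpalladium species, and the donor-rich aryl group of 5 migrates to CO readily. The diketone is deprotonated as it forms, which shields it from a second acylation and accounts for the third equivalent of base, added slowly so that free silylamide does not stand under CO. The methyl and methoxymethyl ethers are inert to the base and to palladium.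

Step 10
Reactants: 13 1-[2-hydroxy-3,6-dimethoxy-4-(methoxymethoxy)phenyl]-3-[4-methoxy-3,5-bis(methoxymethoxy)phenyl]propane-1,3-dione
Product: 15 2-(3,5-dihydroxy-4-methoxyphenyl)-7-hydroxy-5,8-dimethoxy-4H-chromen-4-one, via triol diketone 14 (not isolated)
Conditions: HCl (3 M in MeOH), 65 °C
Reagents that add atoms: none
Why: Acid-catalysed acetal exchange removes the three methoxymethyl groups. The hydroxyl ortho to the chain on ring A then adds to the ring B carbonyl (6-exo-trig) and the hemiketal loses water to give the pyranone (cyclodehydration of a 2-hydroxyaryl 1,3-diketone). Only this hydroxyl can reach the carbonyl, the order of the two events does not change the outcome, and the methyl ethers survive methanolic HCl.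

## Compound list

1 | 2-methoxybenzene-1,3-diol (2-methoxyresorcinol) | COc1c(O)cccc1O | starting material
2 | 2-methoxy-1,3-bis(methoxymethoxy)benzene | COCOc1cccc(OCOC)c1OC | intermediate
3 | bis(pinacolato)diboron | CC1(C)OB(OC1(C)C)B1OC(C)(C)C(C)(C)O1 | starting material
4 | 2-[4-methoxy-3,5-bis(methoxymethoxy)phenyl]-4,4,5,5-tetramethyl-1,3,2-dioxaborolane | COCOc1cc(B2OC(C)(C)C(C)(C)O2)cc(OCOC)c1OC | intermediate
5 | 5-iodo-2-methoxy-1,3-bis(methoxymethoxy)benzene | COCOc1cc(I)cc(OCOC)c1OC | intermediate
6 | 4-methoxy-3,5-bis(methoxymethoxy)phenol | COCOc1cc(O)cc(OCOC)c1OC | intermediate
7 | 2,5-dimethoxy-1,3-bis(methoxymethoxy)benzene | COCOc1cc(OC)cc(OCOC)c1OC | intermediate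
8 | 2,5-dimethoxybenzene-1,3-diol | COc1cc(O)c(OC)c(O)c1 | intermediate
9 | difluoroboron chelate of 10 (BF2 bridging the carbonyl oxygen and the ortho phenoxide oxygen; 2,2-difluoro-7-hydroxy-5,8-dimethoxy-4-methyl-1,3,2-benzodioxaborinin-3-ium-2-uide) | CC1=[O+][B-](F)(F)Oc2c(OC)c(O)cc(OC)c21 | intermediate
10 | 1-(2,4-dihydroxy-3,6-dimethoxyphenyl)ethan-1-one | CC(=O)c1c(O)c(OC)c(O)cc1OC | intermediate
11 | 1-[2-hydroxy-3,6-dimethoxy-4-(methoxymethoxy)phenyl]ethan-1-one | CC(=O)c1c(O)c(OC)c(OCOC)cc1OC | intermediate
12 | carbon monoxide | [C-]#[O+] | starting material
13 | 1-[2-hydroxy-3,6-dimethoxy-4-(methoxymethoxy)phenyl]-3-[4-methoxy-3,5-bis(methoxymethoxy)phenyl]propane-1,3-dione | COCOc1cc(C(=O)CC(=O)c2c(O)c(OC)c(OCOC)cc2OC)cc(OCOC)c1OC | intermediate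
14 | 1-(2,4-dihydroxy-3,6-dimethoxyphenyl)-3-(3,5-dihydroxy-4-methoxyphenyl)propane-1,3-dione | COc1c(O)cc(C(=O)CC(=O)c2c(O)c(OC)c(O)cc2OC)cc1O | intermediate
15 | 2-(3,5-dihydroxy-4-methoxyphenyl)-7-hydroxy-5,8-dimethoxy-4H-chromen-4-one | COc1c(O)cc(-c2cc(=O)c3c(OC)cc(O)c(OC)c3o2)cc1O | target

## Step count and least certain steps

Total: 10 steps. Longest linear sequence: 9 steps (steps 1, 2, 4, 5, 6, 7, 8, 9 and 10, from 1 to 15). The ring B branch (steps 1, 2 and 3) joins at step 9.

Step 9 (key step).
- Risk: the arylpalladium species may couple with the enolate before it has taken up CO (direct α-arylation). The catalyst may stall because the phenoxide and the diketonate chelate palladium. Silylamide base may be consumed by reaction with CO.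
- Fallback: the one-carbon unit is brought in as a carboxyl group and the diketone is made by Baker–Venkataraman rearrangement. Setting out from 5, iodine–magnesium exchange (i-PrMgCl·LiCl, THF, −20 °C) and quenching with CO2 should give 4-methoxy-3,5-bis(methoxymethoxy)benzoic acid F1 after work-up at pH 4. Carbodiimide esterification (EDC·HCl, DMAP, CH2Cl2) with the phenol of 11 should give 2-acetyl-3,6-dimethoxy-5-(methoxymethoxy)phenyl 4-methoxy-3,5-bis(methoxymethoxy)benzoate F2. KOtBu in THF should then move the aroyl group from oxygen to the methyl carbon, returning to the route at 13.

Step 6.
- Risk: the methoxymethyl cation released on deprotection may be captured by the very electron-rich ring instead of by the solvent, leading to methylene-bridged oligomers. The free resorcinol may also oxidise in air during isolation.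
- Fallback: the acetyl group is introduced before any deprotection. Setting out from 7, directed ortho-lithiation (n-BuLi, TMEDA, THF, 0 °C) at one of the two equivalent ring positions between a methoxymethoxy and a methoxy group, followed by N-methoxy-N-methylacetamide, should give 1-[3,6-dimethoxy-2,4-bis(methoxymethoxy)phenyl]ethan-1-one F3. MgBr2·OEt2 in CH2Cl2 should then cleave only the acetal ortho to the carbonyl, which it can chelate together with the ketone oxygen. This returns to the route at 11 and bypasses 8 and 10.

Step 7.
- Risk: a second acylation at the remaining ring position, or cleavage by the boron Lewis acid of the methyl ether that lies ortho to the new carbonyl at 80 °C.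
- Fallback: setting out from 8, a Hoesch reaction (MeCN, ZnCl2, HCl gas, Et2O, 0 °C) should deposit 1-(2,4-dihydroxy-3,6-dimethoxyphenyl)ethan-1-iminium chloride F4, whose positive charge shuts the ring off from further acylation. Boiling the salt in water should hydrolyse it and return to the route at 10.

Step 10.
- Risk: acid-catalysed retro-Claisen cleavage of the diketone by methanol may compete with ring closure. The formaldehyde equivalents released from three acetals may attack C6 of ring A, the activated position between O5 and O7.
- Fallback: the two events are separated. Setting out from 13, ZnBr2 and propane-1-thiol in CH2Cl2 at 0 °C should transfer the three methoxymethyl groups to sulfur and give triol diketone 14, this time isolated. No formaldehyde equivalent is then present when 14 is cyclodehydrated with catalytic H2SO4 in AcOH at 60 °C, returning to the route at 15. No compound outside the list is made.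

## Further compounds

F1 | step 9 | 4-methoxy-3,5-bis(methoxymethoxy)benzoic acid | COCOc1cc(C(=O)O)cc(OCOC)c1OC
F2 | step 9 | 2-acetyl-3,6-dimethoxy-5-(methoxymethoxy)phenyl 4-methoxy-3,5-bis(methoxymethoxy)benzoate | CC(=O)c1c(OC(=O)c2cc(OCOC)c(OC)c(OCOC)c2)c(OC)c(OCOC)cc1OC
F3 | step 6 | 1-[3,6-dimethoxy-2,4-bis(methoxymethoxy)phenyl]ethan-1-one | CC(=O)c1c(OCOC)c(OC)c(OCOC)cc1OC
F4 | step 7 | 1-(2,4-dihydroxy-3,6-dimethoxyphenyl)ethan-1-iminium chloride | CC(=[NH2+])c1c(O)c(OC)c(O)cc1OC.[Cl-]
F0 | step 10 | none | none
A1 | alternative 1 | 7-(benzyloxy)-4-[(tert-butyldimethylsilyl)oxy]chromane-5,8-diol (racemic) | Oc1cc(OCc2ccccc2)c(O)c2c1C(O[Si](C)(C)C(C)(C)C)CCO2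
A2 | alternative 1 | 3-(benzyloxy)-4-{4-[(tert-butyldimethylsilyl)oxy]-3,4-dihydro-2H-pyran-6-yl}-4-hydroxycyclobut-2-en-1-one (racemic, mixture of diastereomers) | O=C1C=C(OCc2ccccc2)C1(O)C1=CC(O[Si](C)(C)C(C)(C)C)CCO1
A3 | alternative 2 | 7-(benzyloxy)-2-[3,5-bis(benzyloxy)-4-methoxyphenyl]-5,8-dimethoxy-4H-chromen-4-one | COc1c(OCc2ccccc2)cc(-c2cc(=O)c3c(OC)cc(OCc4ccccc4)c(OC)c3o2)cc1OCc1ccccc1
A4 | alternative 2 | 1-[4-(benzyloxy)-2,5-dimethoxyphenyl]-3-[3,5-bis(benzyloxy)-4-methoxyphenyl]propane-1,3-dione | COc1cc(OCc2ccccc2)c(OC)cc1C(=O)CC(=O)c1cc(OCc2ccccc2)c(OC)c(OCc2ccccc2)c1
A5 | alternative 3 | 7-(benzyloxy)-2-[3,5-bis(benzyloxy)-4-hydroxyphenyl]-5,8-dimethoxy-4H-chromen-4-one | Oc1c(OCc2ccccc2)cc(-c2cc(=O)c3c(OC)cc(OCc4ccccc4)c(OC)c3o2)cc1OCc1ccccc1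
A6 | alternative 3 | N-{2-[7-(benzyloxy)-5,8-dimethoxy-4-oxo-4H-chromen-2-yl]-3-(dimethylamino)prop-2-en-1-ylidene}-N-methylmethanaminium hexafluorophosphate | CN(C)C=C(C=[N+](C)C)c1cc(=O)c2c(OC)cc(OCc3ccccc3)c(OC)c2o1.F[P-](F)(F)(F)(F)F
A7 | alternative 3 | 1,3-bis(benzyloxy)propan-2-one | O=C(COCc1ccccc1)COCc1ccccc1
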